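**Retrosynthetic overview**

1. Side chain: the C(sp3)–C(sp2) bond between the ring CH2CH2 arm and the first chain olefin is cut, giving a ring vinyl group (hydroboration, then B-alkyl Suzuki–Miyaura coupling) and a C19 (E)-alkenyl iodide made from farnesyl bromide and propyne.
2. Ring (the only ring, closed once): the bond from the acetoxy-bearing CH to the gem-dimethyl carbon and the bond from the chain-bearing CH to the methyl-bearing olefinic carbon are cut together. This gives (Z)-4-iodopent-3-enal (four ring carbons, ring methyl, oxygen) and the enantioenriched 1,2-bis(boronate) of 4-methylpenta-1,3-diene (two ring carbons, gem-dimethyl, vinyl).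
3. Enabling feature: in the cyclohexene the O–CH, the C(CH3)2 and the allylic CH(chain) are contiguous, and that CH lies next to the ring C(CH3)=CH. The C(CH3)2–CH pair is therefore the shared centre of two overlapping allyl units, so one 1,2-diborylated C6 unit can form both ring bonds: first by allylboration of the aldehyde, then by allyl–alkenyl coupling onto a cis-iodoalkene that already holds the ring olefin.
4. Stereochemistry: one C–B stereocentre from catalytic diboration is transferred to the carbinol carbon; the allylic CH is then set in the ring closure (1,3-cis).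

Key step: step 5

Remark on the chemistry: the antipode of the TADDOL-derived phosphonite ligand in step 1 is assumed to be the one that gives the (S)-bis(boronate) 2; simple reagents (bis(pinacolato)diboron, acetic anhydride, iodine and the like) are given on the reagent lines and are not numbered.

**Step 1**
Reactants: 1 4-methylpenta-1,3-diene
Product: 2 (S)-2,2'-(4-methylpent-3-ene-1,2-diyl)bis(4,4,5,5-tetramethyl-1,3,2-dioxaborolane)
Conditions: B2pin2, Pt(dba)3 (cat.), TADDOL-derived phenylphosphonite ligand (cat.), THF, 60 °C
Reagents that add atoms: bis(pinacolato)diboron, CC1(C)OB(OC1(C)C)B1OC(C)(C)C(C)(C)O1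
Why: Platinum-catalysed enantioselective alkene diboration: a 4,4-disubstituted diene cannot reach the s-cis geometry needed for 1,4-addition, so B–B should add 1,2 across the terminal double bond, and the chiral ligand on zerovalent platinum sets the C–B stereocentre (S).

**Step 2**
Reactants: 3 3-[(tert-butyldimethylsilyl)oxy]propanal
Product: 4 (Z)-tert-butyl[(4-iodopent-3-en-1-yl)oxy]dimethylsilane
Conditions: [Ph3PEt]I, n-BuLi, THF, rt; I2, −78 °C; NaN(SiMe3)2, −20 °C; then 3, −78 °C to rt
Reagents that add atoms: ethyltriphenylphosphonium iodide, CC[P+](c1ccccc1)(c1ccccc1)c1ccccc1.[I-]; iodine, II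
Why: Stork–Zhao olefination: the α-iodo ylide made in the flask should react with the unhindered aldehyde under kinetic control to give the (Z)-2-iodo-2-alkene, which fixes the cis relation later needed between the ring CH2 and the carbon–palladium bond.

**Step 3**
Reactants: 4 (Z)-tert-butyl[(4-iodopent-3-en-1-yl)oxy]dimethylsilane
Product: 5 (Z)-4-iodopent-3-en-1-ol
Conditions: PPTS (cat.), MeOH, rt
Reagents that add atoms: none
Why: Acid-catalysed methanolysis of a primary silyl ether; the alkenyl iodide is inert under these conditions.

**Step 4**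
Reactants: 5 (Z)-4-iodopent-3-en-1-ol
Product: 6 (Z)-4-iodopent-3-enal
Conditions: Dess–Martin periodinane, CH2Cl2, 0 °C; used at once
Reagents that add atoms: none
Why: Dess–Martin oxidation is mild enough to give the β,γ-unsaturated aldehyde without moving the double bond into conjugation.

**Step 5**
Reactants: 2 (S)-2,2'-(4-methylpent-3-ene-1,2-diyl)bis(4,4,5,5-tetramethyl-1,3,2-dioxaborolane); 6 (Z)-4-iodopent-3-enal
Product: 8 (1S,5R)-5-ethenyl-4,6,6-trimethylcyclohex-3-en-1-ol, via O-boryl allyl boronate 7 (not isolated)
Conditions: CH2Cl2, rt, 16 h; then THF (high dilution), Pd(OAc)2 (cat.), SPhos (cat.), aq KOH, 60 °C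
Reagents that add atoms: none
Why: Proposed new method: the α-chiral secondary allyl boronate of 2 first adds to aldehyde 6 through the closed six-membered chair transition state of a carbonyl allylboration (a [3,3]-type metallo-ene transfer), which forms the carbinol–quaternary carbon bond, transposes the double bond and leaves the primary (E)-allyl boronate 7; Pd(OAc)2/SPhos and aqueous KOH then bring about oxidative addition into the (Z)-alkenyl iodide, boron-to-palladium transmetalation with allyl transposition (or, equivalently, 6-exo carbopalladation followed by β-boryl elimination) and reductive elimination, which forms the second ring bond and turns the terminal two carbons into a vinyl group. The closest known reactions are the thermal double allylboration of 1,4-dicarbonyl compounds by diene-derived 1,2-bis(boronates) and the γ-selective Suzuki–Miyaura coupling of allyl boronates with alkenyl halides; their merger in one flask as a ring-closing event is the untested element. The single ring closes in a 6-exo sense at the γ-carbon of the second allyl unit, since α-coupling would need an eight-membered ring holding an (E)-olefin. The carbinol centre (S) is set by 1,3-chirality transfer from the C–B centre of 2 (boron-bearing carbon substituent and aldehyde chain both equatorial in the chair, the axial γ-methyl disfavouring the alternative), and the allylic methine (R) is set in the ring closure, where pseudo-equatorial placement of both the oxygen substituent and the emerging vinyl group should give the 1,3-cis isomer. The step needs γ- over α-selectivity at each allyl unit (secured by the closed transition state in the first event and by ring size in the second) and retention of the (Z)-iodoalkene geometry, which oxidative addition preserves and which becomes the ring olefin.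

**Step 6**
Reactants: 8 (1S,5R)-5-ethenyl-4,6,6-trimethylcyclohex-3-en-1-ol
Product: 9 (1S,5R)-5-ethenyl-4,6,6-trimethylcyclohex-3-en-1-yl acetate
Conditions: Ac2O, pyridine, DMAP (cat.), CH2Cl2, rt
Reagents that add atoms: acetic anhydride, CC(=O)OC(C)=O
Why: DMAP-catalysed acylation should esterify the hindered secondary alcohol next to the quaternary carbon; no other nucleophilic group is present.

**Step 7**
Reactants: 10 (2E,6E)-farnesyl bromide; 11 propyne
Product: 14 (6E,10E)-7,11,15-trimethylhexadeca-6,10,14-trien-2-yne, via 1,3-dilithiopropyne 12 (not isolated), via lithium acetylide 13 (not isolated)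
Conditions: 11, n-BuLi (2 equiv), TMEDA, THF/hexane, −78 to 0 °C; 10, −78 °C to rt; then MeI, DMPU, 0 °C to rt
Reagents that add atoms: iodomethane, CI
Why: Double deprotonation of propyne gives 1,3-dilithiopropyne, whose sp3 carbanion should displace the allylic bromide by SN2; the remaining acetylide is then C-methylated in the same flask, and the farnesyl olefin geometry is untouched.

**Step 8**
Reactants: 14 (6E,10E)-7,11,15-trimethylhexadeca-6,10,14-trien-2-yne
Product: 16 (2E,6E,10E)-2-iodo-7,11,15-trimethylhexadeca-2,6,10,14-tetraene, via alkenylzirconocene chloride 15 (not isolated)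
Conditions: Cp2Zr(H)Cl (excess), THF, rt then 50 °C; I2, 0 °C
Reagents that add atoms: iodine, II
Why: Schwartz hydrozirconation adds Zr–H syn across the alkyne, with zirconium expected on the less hindered methyl-bearing carbon after equilibration with excess reagent, and iodinolysis with retention gives the (E)-2-iodo-2-alkene; trisubstituted olefins do not react.

**Step 9**
Reactants: 9 (1S,5R)-5-ethenyl-4,6,6-trimethylcyclohex-3-en-1-yl acetate; 16 (2E,6E,10E)-2-iodo-7,11,15-trimethylhexadeca-2,6,10,14-tetraene
Product: 18 (1S,5R)-4,6,6-trimethyl-5-[(3E,7E,11E)-3,8,12,16-tetramethylheptadeca-3,7,11,15-tetraen-1-yl]cyclohex-3-en-1-yl acetate (target CNP0313409.1), via B-alkyl-9-BBN adduct 17 (not isolated)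
Conditions: 9, 9-BBN, THF, rt; then 16, Pd(dppf)Cl2 (cat.), AsPh3, Cs2CO3, DMF/H2O, rt
Reagents that add atoms: none
Why: 9-BBN should hydroborate only the monosubstituted vinyl group (anti-Markovnikov), and the B-alkyl Suzuki–Miyaura coupling joins the primary alkylborane to the alkenyl iodide with retention of the E geometry under carbonate conditions that spare the acetate.

**Compound list**

1 | 4-methylpenta-1,3-diene | C=CC=C(C)C | starting material
2 | (S)-2,2'-(4-methylpent-3-ene-1,2-diyl)bis(4,4,5,5-tetramethyl-1,3,2-dioxaborolane) | CC(C)=C[C@H](CB1OC(C)(C)C(C)(C)O1)B1OC(C)(C)C(C)(C)O1 | intermediate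
3 | 3-[(tert-butyldimethylsilyl)oxy]propanal | O=CCCO[Si](C)(C)C(C)(C)C | starting material
4 | (Z)-tert-butyl[(4-iodopent-3-en-1-yl)oxy]dimethylsilane | I/C(C)=C\CCO[Si](C)(C)C(C)(C)C | intermediate
5 | (Z)-4-iodopent-3-en-1-ol | I/C(C)=C\CCO | intermediate
6 | (Z)-4-iodopent-3-enal | I/C(C)=C\CC=O | intermediate
7 | 2-{[(2Z,5S,7E)-2-iodo-6,6-dimethyl-9-(4,4,5,5-tetramethyl-1,3,2-dioxaborolan-2-yl)nona-2,7-dien-5-yl]oxy}-4,4,5,5-tetramethyl-1,3,2-dioxaborolane | I/C(C)=C\C[C@H](OB1OC(C)(C)C(C)(C)O1)C(C)(C)/C=C/CB1OC(C)(C)C(C)(C)O1 | intermediate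
8 | (1S,5R)-5-ethenyl-4,6,6-trimethylcyclohex-3-en-1-ol | O[C@H]1CC=C(C)[C@@H](C=C)C1(C)C | intermediate
9 | (1S,5R)-5-ethenyl-4,6,6-trimethylcyclohex-3-en-1-yl acetate | CC(=O)O[C@H]1CC=C(C)[C@@H](C=C)C1(C)C | intermediate
10 | (2E,6E)-1-bromo-3,7,11-trimethyldodeca-2,6,10-triene (farnesyl bromide) | BrC/C=C(\C)CC/C=C(\C)CCC=C(C)C | starting material
11 | propyne | CC#C | starting material
12 | 1,3-dilithiopropyne | [Li]CC#C[Li] | intermediate
13 | lithium (5E,9E)-6,10,14-trimethylpentadeca-5,9,13-trien-1-yn-1-ide | [Li]C#CCC/C=C(\C)CC/C=C(\C)CCC=C(C)C | intermediate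
14 | (6E,10E)-7,11,15-trimethylhexadeca-6,10,14-trien-2-yne | CC#CCC/C=C(\C)CC/C=C(\C)CCC=C(C)C | intermediate
15 | chlorobis(cyclopentadienyl)[(2E,6E,10E)-7,11,15-trimethylhexadeca-2,6,10,14-tetraen-2-yl]zirconium, Cp2Zr(Cl)(alkenyl) | Cl[Zr](C1C=CC=C1)(C1C=CC=C1)/C(C)=C/CC/C=C(\C)CC/C=C(\C)CCC=C(C)C | intermediate
16 | (2E,6E,10E)-2-iodo-7,11,15-trimethylhexadeca-2,6,10,14-tetraene | I/C(C)=C/CC/C=C(\C)CC/C=C(\C)CCC=C(C)C | intermediate
17 | (1S,5R)-5-[2-(9-borabicyclo[3.3.1]nonan-9-yl)ethyl]-4,6,6-trimethylcyclohex-3-en-1-yl acetate | CC(=O)O[C@H]1CC=C(C)[C@@H](CCB2C3CCCC2CCC3)C1(C)C | intermediate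
18 | (1S,5R)-4,6,6-trimethyl-5-[(3E,7E,11E)-3,8,12,16-tetramethylheptadeca-3,7,11,15-tetraen-1-yl]cyclohex-3-en-1-yl acetate | CC(=O)O[C@H]1CC=C(C)[C@@H](CC/C(C)=C/CC/C=C(\C)CC/C=C(\C)CCC=C(C)C)C1(C)C | target

**Summary**

Total step count: 9. Longest linear sequence: 6 steps (steps 2, 3, 4, 5, 6, 9, from compound 3).

**Steps most likely to fail**

Step 5 (Proposed new method). After the allylboration, ring closure at palladium may be slower than protodeboronation of the allyl boronate, or the second bond may form on the wrong face of the allyl unit and give the 1,3-trans ring. The fallback uses known chemistry, a thermal double allylboration in place of the palladium coupling, and sets out from 2. Compound 2 and butanedial (freshly liberated from 2,5-dimethoxytetrahydrofuran) in CH2Cl2 at rt should undergo two successive carbonyl allylborations through chair transition states, the second one intramolecular, to give (1S,3S,4S)-3-ethenyl-2,2-dimethylcyclohexane-1,4-diol F1. The hydroxyl remote from the quaternary carbon is the less hindered one and should be oxidised selectively with TEMPO/PhI(OAc)2 to (2S,4S)-2-ethenyl-4-hydroxy-3,3-dimethylcyclohexan-1-one F2. Acetylation (Ac2O, DMAP) gives (1S,3S)-3-ethenyl-2,2-dimethyl-4-oxocyclohexyl acetate F3. Kinetic deprotonation at the ring CH2 (KN(SiMe3)2, THF, −78 °C; the methine between carbonyl and quaternary carbon is shielded) and trapping with PhNTf2 gives (1S,5S)-5-ethenyl-6,6-dimethyl-4-{[(trifluoromethyl)sulfonyl]oxy}cyclohex-3-en-1-yl acetate F4. Me2CuLi then replaces the triflate by methyl, and the route is rejoined at 9.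

Step 8. Zirconium may add partly to the inner alkyne carbon, which would give a regioisomeric iodide that is hard to remove and would carry through the coupling. The fallback replaces hydrometalation of the methylalkyne by a silicon-controlled sequence and sets out from 10. Alkylation of lithiated 1-(trimethylsilyl)propyne (n-BuLi, THF, −78 °C) with 10 gives trimethyl[(5E,9E)-6,10,14-trimethylpentadeca-5,9,13-trien-1-yn-1-yl]silane F5. i-Bu2AlH in hexane at 50 °C places aluminium on the silyl-bearing carbon as the anti adduct, and MeLi followed by MeI gives trimethyl[(2E,6E,10E)-7,11,15-trimethylhexadeca-2,6,10,14-tetraen-2-yl]silane F6. Iododesilylation with N-iodosuccinimide, with retention, returns to the route at 16.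

Step 2. The iodo-ylide olefination may lose Z-selectivity or stall, and the β-silyloxy aldehyde may eliminate under the basic conditions. The fallback builds the iodoalkene by alkyne trans-hydrosilylation instead and sets out from commercial pent-3-yn-1-ol. Silylation with 1,1,3,3-tetramethyldisilazane gives dimethyl(pent-3-yn-1-yloxy)silane F7. The cationic ruthenium catalyst [Cp*Ru(MeCN)3]PF6 should effect intramolecular endo-dig trans-hydrosilylation to 2,2,3-trimethyl-5,6-dihydro-2H-1,2-oxasiline F8, in which the ring enforces the cis relation of silicon and chain. Iododesilylation with N-iodosuccinimide in hexafluoroisopropanol, with retention, and aqueous work-up return to the route at 5.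

**Further compounds**

F1 | step 5 | (1S,3S,4S)-3-ethenyl-2,2-dimethylcyclohexane-1,4-diol | O[C@H]1CC[C@H](O)[C@@H](C=C)C1(C)C
F2 | step 5 | (2S,4S)-2-ethenyl-4-hydroxy-3,3-dimethylcyclohexan-1-one | O[C@H]1CCC(=O)[C@@H](C=C)C1(C)C
F3 | step 5 | (1S,3S)-3-ethenyl-2,2-dimethyl-4-oxocyclohexyl acetate | CC(=O)O[C@H]1CCC(=O)[C@@H](C=C)C1(C)C
F4 | step 5 | (1S,5S)-5-ethenyl-6,6-dimethyl-4-{[(trifluoromethyl)sulfonyl]oxy}cyclohex-3-en-1-yl acetate | CC(=O)O[C@H]1CC=C(OS(=O)(=O)C(F)(F)F)[C@@H](C=C)C1(C)C
F5 | step 8 | trimethyl[(5E,9E)-6,10,14-trimethylpentadeca-5,9,13-trien-1-yn-1-yl]silane | C[Si](C)(C)C#CCC/C=C(\C)CC/C=C(\C)CCC=C(C)C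
F6 | step 8 | trimethyl[(2E,6E,10E)-7,11,15-trimethylhexadeca-2,6,10,14-tetraen-2-yl]silane | C[Si](C)(C)/C(C)=C/CC/C=C(\C)CC/C=C(\C)CCC=C(C)C
F7 | step 2 | dimethyl(pent-3-yn-1-yloxy)silane | CC#CCCO[SiH](C)C
F8 | step 2 | 2,2,3-trimethyl-5,6-dihydro-2H-1,2-oxasiline | CC1=CCCO[Si]1(C)C
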